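**Assumption:** (E)-4-oxobut-2-enoic acid (5) is taken as a purchasable material, and the SMILES is read literally, which makes the two ring stereocentres of the acyl (upper) half antipodal to the corresponding centres of the lactone (lower) half.

## Retrosynthetic overview

- The inter-half ester is not made by acylation: the upper-half acid opens a lower-half spiro-epoxide at its CH2 carbon, which creates the ester and the tertiary carbinol together; the last step only frees the acid.
- Because the halves are antipodal in the ring, both come from one achiral trienyl ester by an iminium-catalysed intramolecular Diels–Alder reaction run with one or the other catalyst antipode (cyclohexene formed first, ester tether kept as a temporary γ-lactone).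
- The tether is unzipped by PhSe– opening and selenoxide elimination to a 2-methylidene acid; a carboxylate-relayed oxa-Michael/Horner–Wadsworth–Emmons annulation then adds the hydroxymethyl-acrylate arm (ε-lactone formed, then opened).
- Lower half: iodo-β-lactonisation fixes the quaternary C–O, and alkoxide translactonisation closes the ε-lactone and the epoxide. Upper half: the mirror-image β-lactone extrudes CO2 to an allylic iodide, so the carboxyl is traceless.
- Ring order: cyclohexene → γ-lactone (tether) → ε-lactone → β-lactone → ε-lactone plus epoxide (lower); cyclohexene → the same sequence to the β-lactone → cyclohexene with the new ring C=C (upper).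

## Route

Step 1
Reactants: 1 isobutyraldehyde; 2 triethyl 4-phosphonocrotonate
Product: 3 ethyl (2E,4E)-6-methylhepta-2,4-dienoate
Conditions: LiN(SiMe3)2, THF, −78 → 0 °C
Reagents that add atoms: none
Why: Vinylogous Horner–Wadsworth–Emmons olefination of an unhindered aldehyde gives the (2E,4E)-dienoate under thermodynamic control.

Step 2
Reactants: 3 ethyl (2E,4E)-6-methylhepta-2,4-dienoate
Product: 4 (2E,4E)-6-methylhepta-2,4-dien-1-ol
Conditions: iBu2AlH (2.2 equiv), CH2Cl2, −78 °C
Reagents that add atoms: none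
Why: 1,2-Reduction of the conjugated ester by iBu2AlH gives the dienol without touching the diene geometry.

Step 3
Reactants: 4 (2E,4E)-6-methylhepta-2,4-dien-1-ol; 5 (E)-4-oxobut-2-enoic acid
Product: 6 (2E,4E)-6-methylhepta-2,4-dien-1-yl (2E)-4-oxobut-2-enoate
Conditions: DCC, DMAP (5 mol %), CH2Cl2, 0 °C
Reagents that add atoms: none
Why: Steglich esterification joins diene and dienophile through the ester that later serves as a removable tether; low temperature and little DMAP limit conjugate addition to the enal.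

Step 4
Reactants: 6 (2E,4E)-6-methylhepta-2,4-dien-1-yl (2E)-4-oxobut-2-enoate
Product: 7 (3aR,6S,7S,7aS)-1-oxo-6-(propan-2-yl)-1,3,3a,6,7,7a-hexahydro-2-benzofuran-7-carbaldehyde
Conditions: (2S,5S)-5-benzyl-2-tert-butyl-3-methylimidazolidin-4-one (20 mol %), CF3CO2H (20 mol %), MeCN/H2O 98:2, 0.02 M, 0 → 40 °C
Reagents that add atoms: none
Why: Iminium-catalysed intramolecular Diels–Alder reaction of an E,E-diene with an E-enal through the CHO-endo/tether-exo transition state gives the trans-fused lactone with CHO cis to iPr and to the CH2O arm, and the benzyl group of the (5S) catalyst leaves the Si face of the CHO-bearing carbon open, which fixes the absolute configuration of all four new centres.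

Step 5
Reactants: 7 lactone aldehyde
Product: 9 (3aR,6R,7S,7aS)-7-(dimethoxymethyl)-6-(propan-2-yl)hexahydro-2-benzofuran-1(3H)-one, via saturated lactone aldehyde 8 (not isolated)
Conditions: H2 (1 atm), Pd/C, EtOAc, rt; filter, evaporate; then HC(OMe)3, PPTS (cat.), CH2Cl2, rt
Reagents that add atoms: trimethyl orthoformate, COC(OC)OC
Why: Heterogeneous hydrogenation removes the cis-disubstituted ring alkene without reducing CHO or lactone, and acid-catalysed acetalisation masks the aldehyde against the selenolate of step 6.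

Step 6
Reactants: 9 acetal lactone
Product: 10 (1R,2S,3R,6R)-2-(dimethoxymethyl)-6-[(phenylselanyl)methyl]-3-(propan-2-yl)cyclohexane-1-carboxylic acid
Conditions: PhSeSePh, NaBH4, DMF, 110 °C; then cold dilute HCl to pH 4
Reagents that add atoms: diphenyl diselenide, c1ccccc1[Se][Se]c1ccccc1
Why: SN2 alkyl–oxygen cleavage of the strained trans-fused γ-lactone by the soft selenolate frees the carboxylic acid and places selenium on the CH2 carbon in one operation, with no stereocentre touched.

Step 7
Reactants: 10 seleno acid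
Product: 12 (1R,2S,3R)-2-formyl-6-methylidene-3-(propan-2-yl)cyclohexane-1-carboxylic acid, via methylidene acetal acid 11 (not isolated)
Conditions: H2O2 (30 % aq), pyridine, CH2Cl2, 0 → 40 °C; then 5 % aq. oxalic acid, THF, rt
Reagents that add atoms: water, O
Why: Selenoxide syn-elimination has a single β-hydrogen available and therefore gives only the exocyclic methylene, after which mild aqueous acid hydrolyses the dimethyl acetal.

Step 8
Reactants: 13 (diethoxyphosphoryl)acetic acid; 14 2-(trimethylsilyl)ethanol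
Product: 15 2-(trimethylsilyl)ethyl (diethoxyphosphoryl)acetate
Conditions: DCC, DMAP (cat.), CH2Cl2, 0 °C → rt
Reagents that add atoms: none
Why: Steglich esterification installs the fluoride-labile ester that will carry the lower-half acid to the end.

Step 9
Reactants: 15 2-(trimethylsilyl)ethyl (diethoxyphosphoryl)acetate; 16 paraformaldehyde
Product: 17 2-(trimethylsilyl)ethyl 2-(diethoxyphosphoryl)prop-2-enoate
Conditions: piperidine (cat.), AcOH (cat.), toluene, 110 °C, Dean–Stark
Reagents that add atoms: none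
Why: Knoevenagel condensation of the active methylene with formaldehyde gives the doubly activated vinylphosphonate, as for the known ethyl analogue.

Step 10
Reactants: 12 formyl methylidene acid; 17 2-(trimethylsilyl)ethyl 2-(diethoxyphosphoryl)prop-2-enoate
Product: 19 (1R,2R,3R)-2-[(1E)-3-hydroxy-2-{[2-(trimethylsilyl)ethoxy]carbonyl}prop-1-en-1-yl]-6-methylidene-3-(propan-2-yl)cyclohexane-1-carboxylic acid, via methylidene ε-lactone 18 (not isolated)
Conditions: Cs2CO3 (2.2 equiv), MeCN, 0 °C → rt; then LiOH (1.2 equiv), THF/H2O, 0 °C; HCl to pH 3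
Reagents that add atoms: lithium hydroxide, [Li+].[OH-]
Why: Proposed new method: the caesium carboxylate of 12 adds to the vinylphosphonate (oxa-Michael) and the phosphonate carbanion so formed is trapped by the neighbouring aldehyde in an intramolecular Horner–Wadsworth–Emmons reaction, so the trisubstituted alkene is born inside a seven-membered ring with the only possible geometry (ring carbon trans to the ester); the closest known reactions are alkoxide- and phenoxide-triggered oxa-Michael/HWE annulations to 2,5-dihydrofurans and 2H-chromenes, and LiOH then saponifies the non-conjugated ε-lactone in preference to the hindered conjugated ester.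

Step 11
Reactants: 19 hydroxy acid
Product: 20 2-(trimethylsilyl)ethyl (2E)-2-(hydroxymethyl)-3-[6-(iodomethyl)-8-oxo-3-(propan-2-yl)-7-oxabicyclo[4.2.0]octan-2-yl]prop-2-enoate (cis-fused β-lactone; CH2I, side chain and iPr on one face)
Conditions: I2 (1.1 equiv), NaHCO3, CH2Cl2/H2O, 0 °C, dark
Reagents that add atoms: iodine, [I][I]
Why: Kinetic 4-exo iodolactonisation of the β,γ-unsaturated acid can only give the cis-fused β-lactone, so the new C–O bond at the quaternary carbon is forced onto the face of the carboxyl group and CH2I onto the face of the isopropyl group.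

Step 12
Reactants: 20 iodomethyl β-lactone
Product: 22 2-(trimethylsilyl)ethyl 1-oxo-6-(propan-2-yl)-1,3,5a,6,7,8-hexahydrospiro[2-benzoxepine-9,2'-oxirane]-4-carboxylate (epoxide O on the face of the lactone carbonyl arm; ring centres as in 18), via iodohydrin ε-lactone 21 (not isolated)
Conditions: NaH (1.05 equiv), THF, 0 °C → rt
Reagents that add atoms: none
Why: The primary alkoxide transacylates the strained β-lactone (ring expansion to the ε-lactone) and the tertiary alkoxide released displaces the neighbouring iodide (Williamson epoxide closure), so the oxygen placed in step 11 is kept with retention.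

Step 13
Reactants: 6 trienyl ester
Product: 23 (3aS,6R,7R,7aR)-1-oxo-6-(propan-2-yl)-1,3,3a,6,7,7a-hexahydro-2-benzofuran-7-carbaldehyde (enantiomer of 7)
Conditions: (2R,5R)-5-benzyl-2-tert-butyl-3-methylimidazolidin-4-one (20 mol %), CF3CO2H (20 mol %), MeCN/H2O 98:2, 0.02 M, 0 → 40 °C
Reagents that add atoms: none
Why: The same iminium-catalysed intramolecular Diels–Alder reaction with the antipodal catalyst opens the Re face of the CHO-bearing carbon and delivers the mirror-image series needed for the upper half.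

Step 14
Reactants: 23 enantiomeric lactone aldehyde
Product: 25 (3aS,6S,7R,7aR)-7-(dimethoxymethyl)-6-(propan-2-yl)hexahydro-2-benzofuran-1(3H)-one, via saturated lactone aldehyde 24 (not isolated)
Conditions: H2 (1 atm), Pd/C, EtOAc, rt; filter, evaporate; then HC(OMe)3, PPTS (cat.), CH2Cl2, rt
Reagents that add atoms: trimethyl orthoformate, COC(OC)OC
Why: Hydrogenation and acetalisation as in step 5, with no stereocentre affected.

Step 15
Reactants: 25 acetal lactone
Product: 26 (1S,2R,3S,6S)-2-(dimethoxymethyl)-6-[(phenylselanyl)methyl]-3-(propan-2-yl)cyclohexane-1-carboxylic acid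
Conditions: PhSeSePh, NaBH4, DMF, 110 °C; then cold dilute HCl to pH 4
Reagents that add atoms: diphenyl diselenide, c1ccccc1[Se][Se]c1ccccc1
Why: SN2 lactone opening by selenolate as in step 6.

Step 16
Reactants: 26 seleno acid
Product: 28 (1S,2R,3S)-2-formyl-6-methylidene-3-(propan-2-yl)cyclohexane-1-carboxylic acid, via methylidene acetal acid 27 (not isolated)
Conditions: H2O2 (30 % aq), pyridine, CH2Cl2, 0 → 40 °C; then 5 % aq. oxalic acid, THF, rt
Reagents that add atoms: water, O
Why: Selenoxide syn-elimination and acetal hydrolysis as in step 7.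

Step 17
Reactants: 28 formyl methylidene acid; 17 2-(trimethylsilyl)ethyl 2-(diethoxyphosphoryl)prop-2-enoate
Product: 30 (1S,2S,3S)-2-[(1E)-3-hydroxy-2-{[2-(trimethylsilyl)ethoxy]carbonyl}prop-1-en-1-yl]-6-methylidene-3-(propan-2-yl)cyclohexane-1-carboxylic acid, via methylidene ε-lactone 29 (not isolated)
Conditions: Cs2CO3 (2.2 equiv), MeCN, 0 °C → rt; then LiOH (1.2 equiv), THF/H2O, 0 °C; HCl to pH 3
Reagents that add atoms: lithium hydroxide, [Li+].[OH-]
Why: Proposed new method: the same carboxylate-relayed oxa-Michael/intramolecular Horner–Wadsworth–Emmons annulation as in step 10 (carboxylate adds to the vinylphosphonate, the carbanion olefinates the adjacent aldehyde within a seven-membered ring, which fixes the alkene geometry; closest precedent alkoxide-triggered oxa-Michael/HWE annulations), followed by selective saponification of the ε-lactone.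

Step 18
Reactants: 30 hydroxy acid
Product: 31 enantiomer of 20 (cis-fused iodomethyl β-lactone of the upper-half series)
Conditions: I2 (1.1 equiv), NaHCO3, CH2Cl2/H2O, 0 °C, dark
Reagents that add atoms: iodine, [I][I]
Why: 4-exo iodolactonisation as in step 11; here the β-lactone serves only to activate the carboxyl for loss.

Step 19
Reactants: 31 iodomethyl β-lactone
Product: 34 (2E)-2-(hydroxymethyl)-3-[(1R,6S)-3-(hydroxymethyl)-6-(propan-2-yl)cyclohex-2-en-1-yl]prop-2-enoic acid, via allylic iodide 32 (not isolated), via diol ester 33 (not isolated)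
Conditions: toluene, 105 °C (−CO2); then LiOH (5 equiv), THF/H2O, rt → 40 °C; HCl to pH 3
Reagents that add atoms: lithium hydroxide, [Li+].[OH-]
Why: Thermal [2+2] cycloreversion of the β-lactone expels CO2 and leaves the ring C=C exactly where the carboxyl stood, after which hydroxide substitutes the primary allylic iodide (SN2) and saponifies the ester; the two ring stereocentres are untouched.

Step 20
Reactants: 34 upper-half diol acid; 22 lower-half spiro-epoxide
Product: 35 2-(trimethylsilyl)ethyl ester of the target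
Conditions: 34 (1.3 equiv), Cs2CO3 (0.3 equiv), DMF, 70 °C
Reagents that add atoms: none
Why: Base-catalysed carboxylate opening of the 2,2-disubstituted epoxide at its CH2 carbon forms the ester C–O bond and the tertiary alcohol in one step with retention at the quaternary carbon, and the hydroxyl groups of 34 are not deprotonated by the catalytic carbonate.

Step 21
Reactants: 35 2-(trimethylsilyl)ethyl ester of the target
Product: 36 CNP0361406.11
Conditions: Bu4NF (3 equiv), THF, 0 °C → rt; aq. NH4Cl
Reagents that add atoms: none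
Why: Fluoride-induced β-elimination of the 2-(trimethylsilyl)ethyl ester releases the acid without acid or metal catalysis, sparing the allylic ε-lactone, the acrylate ester and the alcohols.

## Compound list

1 | isobutyraldehyde (2-methylpropanal) | CC(C)C=O | starting material
2 | triethyl 4-phosphonocrotonate | CCOC(=O)/C=C/CP(=O)(OCC)OCC | starting material
3 | ethyl (2E,4E)-6-methylhepta-2,4-dienoate | CCOC(=O)/C=C/C=C/C(C)C | intermediate
4 | (2E,4E)-6-methylhepta-2,4-dien-1-ol | CC(C)/C=C/C=C/CO | intermediate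
5 | (E)-4-oxobut-2-enoic acid | O=C/C=C/C(=O)O | starting material
6 | (2E,4E)-6-methylhepta-2,4-dien-1-yl (2E)-4-oxobut-2-enoate | CC(C)/C=C/C=C/COC(=O)/C=C/C=O | intermediate
7 | (3aR,6S,7S,7aS)-1-oxo-6-(propan-2-yl)-1,3,3a,6,7,7a-hexahydro-2-benzofuran-7-carbaldehyde | CC(C)[C@H]1C=C[C@H]2COC(=O)[C@@H]2[C@H]1C=O | intermediate
8 | (3aR,6R,7S,7aS)-1-oxo-6-(propan-2-yl)octahydro-2-benzofuran-7-carbaldehyde | CC(C)[C@H]1CC[C@H]2COC(=O)[C@@H]2[C@H]1C=O | intermediate (not isolated)
9 | (3aR,6R,7S,7aS)-7-(dimethoxymethyl)-6-(propan-2-yl)hexahydro-2-benzofuran-1(3H)-one | CC(C)[C@H]1CC[C@H]2COC(=O)[C@@H]2[C@H]1C(OC)OC | intermediate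
10 | (1R,2S,3R,6R)-2-(dimethoxymethyl)-6-[(phenylselanyl)methyl]-3-(propan-2-yl)cyclohexane-1-carboxylic acid | CC(C)[C@H]1CC[C@@H](C[Se]c2ccccc2)[C@H](C(=O)O)[C@H]1C(OC)OC | intermediate
11 | (1R,2S,3R)-2-(dimethoxymethyl)-6-methylidene-3-(propan-2-yl)cyclohexane-1-carboxylic acid | CC(C)[C@H]1CCC(=C)[C@H](C(=O)O)[C@H]1C(OC)OC | intermediate (not isolated)
12 | (1R,2S,3R)-2-formyl-6-methylidene-3-(propan-2-yl)cyclohexane-1-carboxylic acid | CC(C)[C@H]1CCC(=C)[C@H](C(=O)O)[C@H]1C=O | intermediate
13 | (diethoxyphosphoryl)acetic acid | OC(=O)CP(=O)(OCC)OCC | starting material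
14 | 2-(trimethylsilyl)ethanol | C[Si](C)(C)CCO | starting material
15 | 2-(trimethylsilyl)ethyl (diethoxyphosphoryl)acetate | CCOP(=O)(OCC)CC(=O)OCC[Si](C)(C)C | intermediate
16 | paraformaldehyde (formaldehyde source) | C=O | starting material
17 | 2-(trimethylsilyl)ethyl 2-(diethoxyphosphoryl)prop-2-enoate | C=C(C(=O)OCC[Si](C)(C)C)P(=O)(OCC)OCC | intermediate
18 | 2-(trimethylsilyl)ethyl (5aR,6R,9aR)-9-methylidene-1-oxo-6-(propan-2-yl)-1,3,5a,6,7,8,9,9a-octahydro-2-benzoxepine-4-carboxylate | CC(C)[C@H]1CCC(=C)[C@@H]2C(=O)OCC(C(=O)OCC[Si](C)(C)C)=C[C@@H]12 | intermediate (not isolated)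
19 | (1R,2R,3R)-2-[(1E)-3-hydroxy-2-{[2-(trimethylsilyl)ethoxy]carbonyl}prop-1-en-1-yl]-6-methylidene-3-(propan-2-yl)cyclohexane-1-carboxylic acid | CC(C)[C@H]1CCC(=C)[C@H](C(=O)O)[C@H]1/C=C(\CO)C(=O)OCC[Si](C)(C)C | intermediate
20 | 2-(trimethylsilyl)ethyl (2E)-2-(hydroxymethyl)-3-[6-(iodomethyl)-8-oxo-3-(propan-2-yl)-7-oxabicyclo[4.2.0]octan-2-yl]prop-2-enoate (cis-fused β-lactone; CH2I, side chain and iPr on one face) | CC(C)[C@H]1CC[C@]2(CI)OC(=O)[C@@H]2[C@H]1/C=C(\CO)C(=O)OCC[Si](C)(C)C | intermediate
21 | 2-(trimethylsilyl)ethyl 9-hydroxy-9-(iodomethyl)-1-oxo-6-(propan-2-yl)-1,3,5a,6,7,8,9,9a-octahydro-2-benzoxepine-4-carboxylate (OH on the face of the lactone carbonyl arm, CH2I on the face of iPr) | CC(C)[C@H]1CC[C@@](O)(CI)[C@@H]2C(=O)OCC(C(=O)OCC[Si](C)(C)C)=C[C@@H]12 | intermediate (not isolated)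
22 | 2-(trimethylsilyl)ethyl 1-oxo-6-(propan-2-yl)-1,3,5a,6,7,8-hexahydrospiro[2-benzoxepine-9,2'-oxirane]-4-carboxylate (epoxide O on the face of the lactone carbonyl arm; ring centres as in 18) | CC(C)[C@H]1CC[C@@]3(CO3)[C@@H]2C(=O)OCC(C(=O)OCC[Si](C)(C)C)=C[C@@H]12 | intermediate
23 | (3aS,6R,7R,7aR)-1-oxo-6-(propan-2-yl)-1,3,3a,6,7,7a-hexahydro-2-benzofuran-7-carbaldehyde (enantiomer of 7) | CC(C)[C@@H]1C=C[C@@H]2COC(=O)[C@H]2[C@@H]1C=O | intermediate
24 | (3aS,6S,7R,7aR)-1-oxo-6-(propan-2-yl)octahydro-2-benzofuran-7-carbaldehyde (enantiomer of 8) | CC(C)[C@@H]1CC[C@@H]2COC(=O)[C@H]2[C@@H]1C=O | intermediate (not isolated)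
25 | (3aS,6S,7R,7aR)-7-(dimethoxymethyl)-6-(propan-2-yl)hexahydro-2-benzofuran-1(3H)-one (enantiomer of 9) | CC(C)[C@@H]1CC[C@@H]2COC(=O)[C@H]2[C@@H]1C(OC)OC | intermediate
26 | (1S,2R,3S,6S)-2-(dimethoxymethyl)-6-[(phenylselanyl)methyl]-3-(propan-2-yl)cyclohexane-1-carboxylic acid (enantiomer of 10) | CC(C)[C@@H]1CC[C@H](C[Se]c2ccccc2)[C@@H](C(=O)O)[C@@H]1C(OC)OC | intermediate
27 | (1S,2R,3S)-2-(dimethoxymethyl)-6-methylidene-3-(propan-2-yl)cyclohexane-1-carboxylic acid (enantiomer of 11) | CC(C)[C@@H]1CCC(=C)[C@@H](C(=O)O)[C@@H]1C(OC)OC | intermediate (not isolated)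
28 | (1S,2R,3S)-2-formyl-6-methylidene-3-(propan-2-yl)cyclohexane-1-carboxylic acid (enantiomer of 12) | CC(C)[C@@H]1CCC(=C)[C@@H](C(=O)O)[C@@H]1C=O | intermediate
29 | 2-(trimethylsilyl)ethyl (5aS,6S,9aS)-9-methylidene-1-oxo-6-(propan-2-yl)-1,3,5a,6,7,8,9,9a-octahydro-2-benzoxepine-4-carboxylate (enantiomer of 18) | CC(C)[C@@H]1CCC(=C)[C@H]2C(=O)OCC(C(=O)OCC[Si](C)(C)C)=C[C@H]12 | intermediate (not isolated)
30 | (1S,2S,3S)-2-[(1E)-3-hydroxy-2-{[2-(trimethylsilyl)ethoxy]carbonyl}prop-1-en-1-yl]-6-methylidene-3-(propan-2-yl)cyclohexane-1-carboxylic acid (enantiomer of 19) | CC(C)[C@@H]1CCC(=C)[C@@H](C(=O)O)[C@@H]1/C=C(\CO)C(=O)OCC[Si](C)(C)C | intermediate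
31 | enantiomer of 20 (cis-fused iodomethyl β-lactone, upper-half series) | CC(C)[C@@H]1CC[C@@]2(CI)OC(=O)[C@H]2[C@@H]1/C=C(\CO)C(=O)OCC[Si](C)(C)C | intermediate
32 | 2-(trimethylsilyl)ethyl (2E)-2-(hydroxymethyl)-3-[3-(iodomethyl)-6-(propan-2-yl)cyclohex-2-en-1-yl]prop-2-enoate (ring configuration as in 34) | CC(C)[C@@H]1CCC(CI)=C[C@@H]1/C=C(\CO)C(=O)OCC[Si](C)(C)C | intermediate (not isolated)
33 | 2-(trimethylsilyl)ethyl (2E)-2-(hydroxymethyl)-3-[(1R,6S)-3-(hydroxymethyl)-6-(propan-2-yl)cyclohex-2-en-1-yl]prop-2-enoate | CC(C)[C@@H]1CCC(CO)=C[C@@H]1/C=C(\CO)C(=O)OCC[Si](C)(C)C | intermediate (not isolated)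
34 | (2E)-2-(hydroxymethyl)-3-[(1R,6S)-3-(hydroxymethyl)-6-(propan-2-yl)cyclohex-2-en-1-yl]prop-2-enoic acid | CC(C)[C@@H]1CCC(CO)=C[C@@H]1/C=C(\CO)C(=O)O | intermediate
35 | 2-(trimethylsilyl)ethyl ester of the target (ester of the ring-alkene carboxyl) | CC(C)[C@H]1CC[C@@](O)(COC(=O)/C(=C/[C@H]2C=C(CO)CC[C@H]2C(C)C)CO)[C@@H]2C(=O)OCC(C(=O)OCC[Si](C)(C)C)=C[C@@H]12 | intermediate
36 | CNP0361406.11 | CC(C)[C@H]1CC[C@@](O)(COC(=O)/C(=C/[C@H]2C=C(CO)CC[C@H]2C(C)C)CO)[C@@H]2C(=O)OCC(C(=O)O)=C[C@@H]12 | target

## Step count and risk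

Total step count: 21. Longest linear sequence: 12 steps (1–7, 10–12, 20, 21; the upper-half line 1–3, 13–21 is equally long).

Three steps most likely to fail:

**Step 4 (step 13 is its mirror image and carries the same risk).** The ester tether must adopt its less favoured conformation for the cycloaddition, and no iminium-catalysed example with such a tether is known. The fallback sets out from 4 and comes back at 8. The dienol 4 is silylated (tBuMe2SiCl, imidazole, DMF) to the dienyl silyl ether F1. F1 undergoes an intermolecular iminium-catalysed Diels–Alder reaction with commercial ethyl (E)-4-oxobut-2-enoate under the same (2S,5S) catalyst to give the cyclohexene ester aldehyde F2; the CHO-bearing carbon bonds to the isopropyl-substituted diene terminus because that terminus carries the better donor, and CHO is endo. Hydrogenation (H2, Pd/C, EtOAc) gives the saturated ester aldehyde F3, HF·pyridine in MeCN gives the hydroxy ester F4, and PPTS in toluene at 80 °C lactonises F4 to 8.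

**Step 10 (step 17 is its mirror image).** The carboxylate is a weak Michael donor and the aldehyde of 12 can epimerise under base. The fallback sets out from 12 and 15 and comes back at 19. Phosphonate 15 is hydroxymethylated (aq. HCHO, K2CO3 cat., 0 °C) to the β-hydroxy phosphonate F5 and silylated (tBuMe2SiCl, imidazole) to the silyl ether phosphonate F6. The sodium salt of F6 (NaH, THF, −78 → 0 °C, 2.2 equiv) olefinates 12 in an ordinary intermolecular, thermodynamically E-selective Horner–Wadsworth–Emmons reaction to the silyloxymethyl acrylate acid F7, and HF·pyridine removes the silyl group to give 19.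

**Step 20.** The epoxide CH2 sits next to a quaternary carbon and the nucleophile is a bulky, unprotected hydroxy acid. The fallback sets out from 22 and 34 and comes back at 36; it makes the ester by acylation instead.
- Lower half: epoxide 22 is opened with the small nucleophile CsO2CH (HCO2H, DMF, 60 °C) to the hydroxy formate F8, and NaHCO3 in MeOH cleaves the formate to the diol lactone F9.
- Upper half: acid 34 is persilylated (tBuMe2SiCl, imidazole) to the tris-silyl compound F10, and K2CO3 in MeOH/H2O cleaves the silyl ester to the bis-silyl ether acid F11.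
- Union: Yamaguchi esterification (2,4,6-trichlorobenzoyl chloride, Et3N, DMAP, toluene) acylates only the primary hydroxyl of F9 to give the protected diester F12, and Bu4NF removes both silyl ethers and the 2-(trimethylsilyl)ethyl ester to give 36.

Further compounds
F1 | step 4 | tert-butyl(dimethyl){[(2E,4E)-6-methylhepta-2,4-dien-1-yl]oxy}silane | CC(C)/C=C/C=C/CO[Si](C)(C)C(C)(C)C
F2 | step 4 | ethyl 2-({[tert-butyl(dimethyl)silyl]oxy}methyl)-6-formyl-5-(propan-2-yl)cyclohex-3-ene-1-carboxylate (substituents arranged as in 7) | CC(C)[C@H]1C=C[C@@H](CO[Si](C)(C)C(C)(C)C)[C@H](C(=O)OCC)[C@H]1C=O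
F3 | step 4 | ethyl 6-({[tert-butyl(dimethyl)silyl]oxy}methyl)-2-formyl-3-(propan-2-yl)cyclohexane-1-carboxylate (substituents arranged as in 8) | CC(C)[C@H]1CC[C@@H](CO[Si](C)(C)C(C)(C)C)[C@H](C(=O)OCC)[C@H]1C=O
F4 | step 4 | ethyl 2-formyl-6-(hydroxymethyl)-3-(propan-2-yl)cyclohexane-1-carboxylate (substituents arranged as in 8) | CC(C)[C@H]1CC[C@@H](CO)[C@H](C(=O)OCC)[C@H]1C=O
F5 | step 10 | 2-(trimethylsilyl)ethyl 2-(diethoxyphosphoryl)-3-hydroxypropanoate (racemic) | CCOP(=O)(OCC)C(CO)C(=O)OCC[Si](C)(C)C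
F6 | step 10 | 2-(trimethylsilyl)ethyl 3-{[tert-butyl(dimethyl)silyl]oxy}-2-(diethoxyphosphoryl)propanoate (racemic) | CCOP(=O)(OCC)C(CO[Si](C)(C)C(C)(C)C)C(=O)OCC[Si](C)(C)C
F7 | step 10 | tert-butyldimethylsilyl ether of 19 at the primary hydroxyl | CC(C)[C@H]1CCC(=C)[C@H](C(=O)O)[C@H]1/C=C(\CO[Si](C)(C)C(C)(C)C)C(=O)OCC[Si](C)(C)C
F8 | step 20 | formate of the primary hydroxyl of the diol from 22 (tertiary OH free) | CC(C)[C@H]1CC[C@@](O)(COC=O)[C@@H]2C(=O)OCC(C(=O)OCC[Si](C)(C)C)=C[C@@H]12
F9 | step 20 | 2-(trimethylsilyl)ethyl 9-hydroxy-9-(hydroxymethyl)-1-oxo-6-(propan-2-yl)-1,3,5a,6,7,8,9,9a-octahydro-2-benzoxepine-4-carboxylate (configuration as in 21) | CC(C)[C@H]1CC[C@@](O)(CO)[C@@H]2C(=O)OCC(C(=O)OCC[Si](C)(C)C)=C[C@@H]12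
F10 | step 20 | tert-butyldimethylsilyl ester of the bis(tert-butyldimethylsilyl) ether of 34 | CC(C)[C@@H]1CCC(CO[Si](C)(C)C(C)(C)C)=C[C@@H]1/C=C(\CO[Si](C)(C)C(C)(C)C)C(=O)O[Si](C)(C)C(C)(C)C
F11 | step 20 | bis(tert-butyldimethylsilyl) ether of 34 (free acid) | CC(C)[C@@H]1CCC(CO[Si](C)(C)C(C)(C)C)=C[C@@H]1/C=C(\CO[Si](C)(C)C(C)(C)C)C(=O)O
F12 | step 20 | bis(tert-butyldimethylsilyl) ether of 35 | CC(C)[C@H]1CC[C@@](O)(COC(=O)/C(=C/[C@H]2C=C(CO[Si](C)(C)C(C)(C)C)CC[C@H]2C(C)C)CO[Si](C)(C)C(C)(C)C)[C@@H]2C(=O)OCC(C(=O)OCC[Si](C)(C)C)=C[C@@H]12
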